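Count what is left of the left-handed substrate, not what has been made.

common to all: left-handed substrate 10 mM; right-handed substrate 10 mM; racemization catalyst 0.26 mM

| run | reagent | remark | time |
|---|---|---|---|
| beta | 23 mM | run made earlier |  |
| epsilon | 31 mM | run made earlier |  |
| eta | 50 mM | run made earlier |  |
| Thursday's | 22.0 mM |  | 4.0 h |
| Monday's | 44.0 mM |  | 4.0 h |

| beta: time / min | beta: left-handed product / % | epsilon: time / min | epsilon: left-handed product / % | eta: time / min | eta: left-handed product / % |
|---|---|---|---|---|---|
| 25.0 | 2.1 | 10.0 | 1.3 | 10.0 | 1.7 |
| 50.0 | 4.4 | 30.0 | 4.9 | 30.0 | 5.9 |
| 80.0 | 7.4 | 60.0 | 6.1 | 60.0 | 10.7 |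
| 90.0 | 7.9 | 80.0 | 9.1 | 80.0 | 12.9 |
| 120 | 9.9 | 120 | 12.3 | 120 | 18.4 |

(readings scatter by 0.5 percentage points)

- reagent is single-handed; left-handed substrate and right-handed substrate are mirror images of each other, charged as a racemate, each of them at the stated concentration
- the handed part of reagent does not stay in what it makes, so the products of the two hands are mirror images too

* which of the two there is more of at the end, Thursday's (right-handed product / left-handed product)
* which of the two there is more of at the end, Monday's (right-handed product / left-handed product)
* how much left-handed product is there at the end, in percent of the left-handed substrate and right-handed substrate together charged: Thursday's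
* how much left-handed product is there at the end, in percent of the left-handed substrate and right-handed substrate together charged: Monday's

My own reckoning takes the reagent as staying near its charge (pseudo-first-order). The left-handed substrate then dies away with one number, the exposure N: rate constant times c_reagent times time.

  left-handed substrate left = exp(−N)
  left-handed product = (1 − exp(−N)) / 2, as a share of both substrates charged

Turned round, the last reading of each run, at 120 min, gives N: 0.221 in beta, 0.282 in epsilon, 0.459 in eta. If one number is enough, eta's N over beta's should match their reagent ratio of 2.17. The readings give 2.08, a gap that a scatter of 0.5 percentage points covers. But these runs share one catalyst charge and stop at half the asked time, so neither is tested.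

0.407 is the pooled exposure at Thursday's reagent and time, N. Monday's, with twice the reagent, is 0.814. That gives 16.7% and 27.8%. The readings do not show the right-handed product, so I reckon no hand.

The forecast says left-handed product for Thursday's and left-handed product for Monday's, with 16% and 28%. Its Thursday's figure stands a little below mine. On the hand it says: “tentatively expect left product to lead”.

The flask gives 16.3% on Thursday's and 28.1% on Monday's, and left-handed product leads in each. Right-handed product is 0.126% on Thursday's and 0.249% on Monday's.

    left-handed substrate + racemization catalyst ⇌ right-handed substrate + racemization catalyst, rate k1*[racemization catalyst]*[left-handed substrate] forward; the back reaction follows from the equilibrium constant (k = 7.80 M⁻¹ min⁻¹)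
    reagent + right-handed substrate → right-handed product (k = 5.30 × 10⁻⁴ M⁻¹ min⁻¹)
    2 racemization catalyst → spent catalyst (k = 2.70 M⁻¹ min⁻¹)
    reagent + left-handed substrate → left-handed product (k = 0.0790 M⁻¹ min⁻¹)

Monday's ends above Thursday's because of its reagent: without the difference in reagent from Thursday's, taken away with all else held, Monday's left-handed product falls from 28.1% to 16.3%. Twice the exposure gave 1.72 times the product in the flask, and the fraction left had said 1.66.

A neighbour of Thursday's with 88 mM of reagent has N = 1.63, which gives 40.2%. The flask gives 43.0%.

The readings are calculated on assumed constants; the scatter is artificial.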